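**Plan**

- Retrosynthesis: the 5-OH is released last from its methyl ether. C4=O and C2=C3 are traced back (dehydrogenation, alcohol oxidation, Markovnikov hydration) to the C3=C4 alkene of a 2-aryl-2H-chromene.
- Ring C is then cut at C4a–C4 and O1–C2, which both come from one aryl 1-arylpropargyl ether. That ether is cut at O–CH (Mitsunobu), the carbinol at CH–C≡C (ethynyl Grignard) and the aldehyde at aryl–CHO (Vilsmeier).
- Enabling feature: O1 and C4 sit on the adjacent ring A carbons C8a and C4a. In 2,3,5-trimethoxyphenol the carbon that becomes C4a is the only unsubstituted position ortho to the oxygen (the other, future C8, carries OMe), so a [3,3] shift can only deliver the 5,7,8-oxygenation pattern.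
- Forward: ring A is made as 2,3,5-trimethoxyphenol (steps 1–4) and ring B as the propargylic alcohol (steps 5–6). They are joined through oxygen (step 7), ring C closes in step 8, and steps 9–12 adjust the oxidation level and free the 5-OH.
- Stereochemistry: the target is achiral. C2 (step 8) and C4 (step 9) arise without control and are erased in steps 11 and 10.

Key step: step 8

Assumption: compounds 1, 7 and 10 (as a THF solution) are purchased; every chiral intermediate is carried as a racemate or epimer mixture and is drawn without configuration.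

**Route**

Step 1
Reactants: 1 2-hydroxy-4,6-dimethoxybenzaldehyde
Product: 2 2-(benzyloxy)-4,6-dimethoxybenzaldehyde
Conditions: BnBr, K2CO3, DMF, 60 °C
Reagents that add atoms: benzyl bromide, BrCc1ccccc1
Why: Williamson etherification, in which carbonate deprotonates the chelated ortho-hydroxyl and the phenoxide displaces bromide, masking the oxygen that later becomes O1 while the formyl carbon is converted into the neighbouring methoxy-bearing position.

Step 2
Reactants: 2 2-(benzyloxy)-4,6-dimethoxybenzaldehyde
Product: 4 2-(benzyloxy)-4,6-dimethoxyphenol, via aryl formate 3 (not isolated)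
Conditions: mCPBA, CH2Cl2, 0 °C to rt; aq. NaHCO3 wash; then MeOH, Et3N (cat.), rt
Reagents that add atoms: 3-chloroperoxybenzoic acid (mCPBA), OOC(=O)c1cccc(Cl)c1
Why: Baeyer–Villiger (Dakin-type) oxidation, in which three alkoxy donors ortho and para to the formyl group make the aryl group migrate in the Criegee adduct to give formate 3, which mild methanolysis cleaves once the peracid has been washed out.

Step 3
Reactants: 4 2-(benzyloxy)-4,6-dimethoxyphenol
Product: 5 1-(benzyloxy)-2,3,5-trimethoxybenzene
Conditions: MeI, K2CO3, DMF, rt to 40 °C, Ar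
Reagents that add atoms: iodomethane, CI
Why: Williamson O-methylation of the only free hydroxyl fixes the future 8-OMe while the benzyl ether keeps the future O1 distinguishable.

Step 4
Reactants: 5 1-(benzyloxy)-2,3,5-trimethoxybenzene
Product: 6 2,3,5-trimethoxyphenol
Conditions: H2 (1 atm), 10% Pd/C, EtOAc/MeOH, rt
Reagents that add atoms: none
Why: Catalytic hydrogenolysis cleaves the benzylic C–O bond only, since aryl methyl ethers are inert, so the single hydroxyl that will become O1 is released.

Step 5
Reactants: 7 1,2,3,4-tetramethoxybenzene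
Product: 9 2,3,4,5-tetramethoxybenzaldehyde, via iminium chloride 8 (not isolated)
Conditions: POCl3, DMF, 0 to 80 °C; then H2O, 0 °C to rt
Reagents that add atoms: N,N-dimethylformamide, CN(C)C=O; water, O
Why: Vilsmeier–Haack formylation, in which the two free ring positions are equivalent and each is activated by an ortho- and a para-methoxy group, so the chloroiminium electrophile should give a single iminium salt 8 that aqueous work-up hydrolyses to the aldehyde.

Step 6
Reactants: 9 2,3,4,5-tetramethoxybenzaldehyde; 10 ethynylmagnesium bromide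
Product: 11 rac-1-(2,3,4,5-tetramethoxyphenyl)prop-2-yn-1-ol
Conditions: THF, 0 °C to rt; aq. NH4Cl
Reagents that add atoms: none
Why: Grignard 1,2-addition of the acetylide to the aldehyde gives the propargylic carbinol as a racemate, which is acceptable because this centre is lost in step 8.

Step 7
Reactants: 6 2,3,5-trimethoxyphenol; 11 rac-1-(2,3,4,5-tetramethoxyphenyl)prop-2-yn-1-ol
Product: 12 rac-1,2,5-trimethoxy-3-{[1-(2,3,4,5-tetramethoxyphenyl)prop-2-yn-1-yl]oxy}benzene
Conditions: PPh3, DIAD, toluene, 0 °C to rt
Reagents that add atoms: none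
Why: Mitsunobu reaction, in which the phenol displaces the alkoxyphosphonium of the secondary propargylic alcohol at the carbinol carbon, a standard entry to aryl 1-substituted propargyl ethers, with low temperature and a non-polar solvent chosen to keep the activated benzylic centre on the SN2 path.

Step 8
Reactants: 12 rac-1,2,5-trimethoxy-3-{[1-(2,3,4,5-tetramethoxyphenyl)prop-2-yn-1-yl]oxy}benzene
Product: 16 rac-5,7,8-trimethoxy-2-(2,3,4,5-tetramethoxyphenyl)-2H-chromene, via allenyl dienone 13 (not isolated), via allenyl phenol 14 (not isolated), via quinone methide 15 (not isolated)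
Conditions: PhNEt2 (degassed), 185 °C, Ar
Reagents that add atoms: none
Why: Heating drives an aromatic propargyl Claisen [3,3] shift that breaks the O–CH bond and joins the alkyne terminus to C6 of the phenoxy ring (the C4a–C4 bond), giving dienone 13, which enolises to allenyl phenol 14; a 1,5-hydrogen shift from O–H to the central allene carbon then gives the (Z)-ortho-quinone methide 15, whose oxa-6π electrocyclisation forms O1–C2 and re-aromatises ring A. The closest known reaction type is the thermal conversion of aryl propargyl ethers, 1-aryl-substituted ones included, into 2H-chromenes in hot N,N-diethylaniline. The pyran ring closes pericyclically, by a thermal disrotatory six-electron electrocyclisation of the cis-dienone, and the six-membered transition state of the hydrogen shift necessarily sets the exocyclic Z geometry that this closure requires. C2 is the only new stereocentre and forms without control as a racemate, because the propargylic configuration is lost at planar 15; it is erased in step 11. Regioselectivity is secured by the substrate, since C2 of the phenoxy ring carries OMe and only migration to C6 can end in an aromatic product. Chemoselectivity for the concerted path over heterolysis of the doubly activated benzylic C–O bond and over phenoxide 5-exo addition to the allene (benzofuran formation) should follow from the non-polar, weakly basic, salt-free medium and from the 1-aryl group, which lowers the temperature needed.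

Step 9
Reactants: 16 rac-5,7,8-trimethoxy-2-(2,3,4,5-tetramethoxyphenyl)-2H-chromene
Product: 17 rac-5,7,8-trimethoxy-2-(2,3,4,5-tetramethoxyphenyl)-3,4-dihydro-2H-chromen-4-ol (C4 epimer mixture)
Conditions: Co(acac)2 (cat.), PhSiH3, O2 (1 atm), THF, rt
Reagents that add atoms: dioxygen, O=O
Why: Mukaiyama hydration, in which a cobalt hydride formed from the silane transfers a hydrogen atom to C3 so that the radical sits at benzylic C4 (stabilised by ring A), captures O2 and is reduced by the silane to the alcohol under neutral conditions that spare the C2–O1 ether; the C4 configuration is uncontrolled and irrelevant because step 10 removes it.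

Step 10
Reactants: 17 rac-5,7,8-trimethoxy-2-(2,3,4,5-tetramethoxyphenyl)-3,4-dihydro-2H-chromen-4-ol
Product: 18 rac-5,7,8-trimethoxy-2-(2,3,4,5-tetramethoxyphenyl)-2,3-dihydro-4H-chromen-4-one
Conditions: Dess–Martin periodinane, CH2Cl2, rt
Reagents that add atoms: none
Why: Dess–Martin oxidation of a secondary benzylic alcohol to the aryl ketone proceeds under mild conditions that tolerate the electron-rich arenes and the C2 aryl ether, and both C4 epimers converge on one flavanone.

Step 11
Reactants: 18 rac-5,7,8-trimethoxy-2-(2,3,4,5-tetramethoxyphenyl)-2,3-dihydro-4H-chromen-4-one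
Product: 20 5,7,8-trimethoxy-2-(2,3,4,5-tetramethoxyphenyl)-4H-chromen-4-one, via 3-iodoflavanone 19 (not isolated)
Conditions: I2 (cat.), DMSO, 130 °C
Reagents that add atoms: none
Why: Iodine/DMSO dehydrogenation of a flavanone, in which the enol is iodinated at C3 to give 19, HI is eliminated across C2–C3 to form the conjugated chromone, and DMSO re-oxidises HI to I2 so that iodine stays catalytic and ring iodination is limited; the C2 stereocentre is removed.

Step 12
Reactants: 20 5,7,8-trimethoxy-2-(2,3,4,5-tetramethoxyphenyl)-4H-chromen-4-one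
Product: 22 5-hydroxy-7,8-dimethoxy-2-(2,3,4,5-tetramethoxyphenyl)-4H-chromen-4-one, via dichloroboron chelate 21 (not isolated)
Conditions: BCl3 (1.2 equiv), CH2Cl2, −78 to 0 °C; then H2O
Reagents that add atoms: none
Why: Chelation-controlled Lewis-acid ether cleavage, in which BCl3 binds between C4=O and the peri 5-OMe oxygen so that chloride removes only that methyl to give chelate 21, hydrolysed on work-up; this is the standard selective 5-O-demethylation of polymethoxyflavones and should leave the other six methoxy groups intact at low temperature with about one equivalent of reagent.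

**Compound list**

1 | 2-hydroxy-4,6-dimethoxybenzaldehyde | COc1cc(O)c(C=O)c(OC)c1 | starting material
2 | 2-(benzyloxy)-4,6-dimethoxybenzaldehyde | COc1cc(OCc2ccccc2)c(C=O)c(OC)c1 | intermediate
3 | 2-(benzyloxy)-4,6-dimethoxyphenyl formate | COc1cc(OCc2ccccc2)c(OC=O)c(OC)c1 | intermediate (not isolated)
4 | 2-(benzyloxy)-4,6-dimethoxyphenol | COc1cc(OCc2ccccc2)c(O)c(OC)c1 | intermediate
5 | 1-(benzyloxy)-2,3,5-trimethoxybenzene | COc1cc(OCc2ccccc2)c(OC)c(OC)c1 | intermediate
6 | 2,3,5-trimethoxyphenol | COc1cc(O)c(OC)c(OC)c1 | intermediate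
7 | 1,2,3,4-tetramethoxybenzene | COc1ccc(OC)c(OC)c1OC | starting material
8 | N-methyl-N-[(2,3,4,5-tetramethoxyphenyl)methylidene]methanaminium chloride | COc1cc(C=[N+](C)C)c(OC)c(OC)c1OC.[Cl-] | intermediate (not isolated)
9 | 2,3,4,5-tetramethoxybenzaldehyde | COc1cc(C=O)c(OC)c(OC)c1OC | intermediate
10 | ethynylmagnesium bromide | C#C[Mg]Br | starting material
11 | rac-1-(2,3,4,5-tetramethoxyphenyl)prop-2-yn-1-ol | C#CC(O)c1cc(OC)c(OC)c(OC)c1OC | intermediate
12 | rac-1,2,5-trimethoxy-3-{[1-(2,3,4,5-tetramethoxyphenyl)prop-2-yn-1-yl]oxy}benzene | C#CC(Oc1cc(OC)cc(OC)c1OC)c1cc(OC)c(OC)c(OC)c1OC | intermediate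
13 | 2,3,5-trimethoxy-6-[3-(2,3,4,5-tetramethoxyphenyl)propa-1,2-dien-1-yl]cyclohexa-2,4-dien-1-one (stereoisomer mixture) | O=C1C(OC)=C(OC)C=C(OC)C1C=C=Cc1cc(OC)c(OC)c(OC)c1OC | intermediate (not isolated)
14 | rac-2,3,5-trimethoxy-6-[3-(2,3,4,5-tetramethoxyphenyl)propa-1,2-dien-1-yl]phenol | Oc1c(OC)c(OC)cc(OC)c1C=C=Cc1cc(OC)c(OC)c(OC)c1OC | intermediate (not isolated)
15 | (6Z)-2,3,5-trimethoxy-6-[3-(2,3,4,5-tetramethoxyphenyl)prop-2-en-1-ylidene]cyclohexa-2,4-dien-1-one (side-chain C=C geometry undefined) | COc1cc(C=C/C=C2\C(=O)C(OC)=C(OC)C=C2OC)c(OC)c(OC)c1OC | intermediate (not isolated)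
16 | rac-5,7,8-trimethoxy-2-(2,3,4,5-tetramethoxyphenyl)-2H-chromene | COc1cc(C2C=Cc3c(OC)cc(OC)c(OC)c3O2)c(OC)c(OC)c1OC | intermediate
17 | rac-5,7,8-trimethoxy-2-(2,3,4,5-tetramethoxyphenyl)-3,4-dihydro-2H-chromen-4-ol (C4 epimer mixture) | COc1cc(C2CC(O)c3c(OC)cc(OC)c(OC)c3O2)c(OC)c(OC)c1OC | intermediate
18 | rac-5,7,8-trimethoxy-2-(2,3,4,5-tetramethoxyphenyl)-2,3-dihydro-4H-chromen-4-one | COc1cc(C2CC(=O)c3c(OC)cc(OC)c(OC)c3O2)c(OC)c(OC)c1OC | intermediate
19 | rac-3-iodo-5,7,8-trimethoxy-2-(2,3,4,5-tetramethoxyphenyl)-2,3-dihydro-4H-chromen-4-one | COc1cc(C2Oc3c(OC)c(OC)cc(OC)c3C(=O)C2I)c(OC)c(OC)c1OC | intermediate (not isolated)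
20 | 5,7,8-trimethoxy-2-(2,3,4,5-tetramethoxyphenyl)-4H-chromen-4-one | COc1cc(-c2cc(=O)c3c(OC)cc(OC)c(OC)c3o2)c(OC)c(OC)c1OC | intermediate
21 | 5-[(dichloroboranyl)oxy]-7,8-dimethoxy-2-(2,3,4,5-tetramethoxyphenyl)-4H-chromen-4-one (carbonyl-chelated) | COc1cc(-c2cc(=O)c3c(OB(Cl)Cl)cc(OC)c(OC)c3o2)c(OC)c(OC)c1OC | intermediate (not isolated)
22 | 5-hydroxy-7,8-dimethoxy-2-(2,3,4,5-tetramethoxyphenyl)-4H-chromen-4-one | COc1cc(-c2cc(=O)c3c(O)cc(OC)c(OC)c3o2)c(OC)c(OC)c1OC | target

**Step count and risks**

Total: 12 steps. Longest linear sequence: 10 steps (steps 1–4 and 7–12); the ring B branch (steps 5–6) joins at step 7.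

Steps most likely to fail:

1. Step 8. Heterolysis of the doubly activated benzylic C–O bond may outrun the concerted shift at the temperature required, with recombination at carbon. Alternatively the phenoxide of the allenyl phenol may add 5-exo to the allene instead of undergoing the hydrogen shift. The fallback builds ring C by the chalcone route and sets out from 6 and 9. Phenol 6 is C-acetylated at its free ortho position (Ac2O, BF3·OEt2, 80 °C; acetate formation and Fries-type shift to the chelated ortho carbon) to give 1-(2-hydroxy-3,4,6-trimethoxyphenyl)ethan-1-one F1. Claisen–Schmidt condensation of F1 with aldehyde 9 (KOH, EtOH, rt) gives (2E)-1-(2-hydroxy-3,4,6-trimethoxyphenyl)-3-(2,3,4,5-tetramethoxyphenyl)prop-2-en-1-one F2. Oxidative cyclisation of F2 with I2 (cat.) in DMSO at 130 °C should give the flavone directly. The fallback comes back to the route at 20, so that only step 12 remains.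

2. Step 7. The alkoxyphosphonium of the electron-rich benzylic alcohol may ionise before the phenol attacks, which would lose regiocontrol (attack at the alkyne terminus, or C-alkylation of the phenol ring) and erode the mass balance. The fallback sets out from 11 and uses copper-catalysed propargylic substitution. Alcohol 11 is acetylated (Ac2O, Et3N, DMAP, CH2Cl2) to rac-1-(2,3,4,5-tetramethoxyphenyl)prop-2-yn-1-yl acetate F3. F3 is then treated with phenol 6, Cu(MeCN)4BF4 (cat.), a 2,6-bis(oxazolinyl)pyridine ligand and iPr2NEt in MeOH at 0 °C. The copper allenylidene formed from the terminal alkyne directs the phenol oxygen to the propargylic carbon. The fallback comes back to the route at 12.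

3. Step 9. The radical chain may abstract the doubly activated C2–H or over-oxidise at C4, giving mixtures and incomplete conversion. The fallback sets out from 16 and replaces the radical hydration by ionic Markovnikov hydration. Oxymercuration (Hg(OAc)2, THF/H2O, rt) places mercury at C3 and hydroxyl at benzylic C4, giving acetato[4-hydroxy-5,7,8-trimethoxy-2-(2,3,4,5-tetramethoxyphenyl)-3,4-dihydro-2H-chromen-3-yl]mercury F4. Demercuration with NaBH4 in aq. NaOH, which also reverses any aryl mercuration, should give the flavan-4-ol. The fallback comes back to the route at 17.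

**Further compounds**

F1 | step 8 | 1-(2-hydroxy-3,4,6-trimethoxyphenyl)ethan-1-one | CC(=O)c1c(O)c(OC)c(OC)cc1OC
F2 | step 8 | (2E)-1-(2-hydroxy-3,4,6-trimethoxyphenyl)-3-(2,3,4,5-tetramethoxyphenyl)prop-2-en-1-one | COc1cc(/C=C/C(=O)c2c(O)c(OC)c(OC)cc2OC)c(OC)c(OC)c1OC
F3 | step 7 | rac-1-(2,3,4,5-tetramethoxyphenyl)prop-2-yn-1-yl acetate | C#CC(OC(C)=O)c1cc(OC)c(OC)c(OC)c1OC
F4 | step 9 | acetato[4-hydroxy-5,7,8-trimethoxy-2-(2,3,4,5-tetramethoxyphenyl)-3,4-dihydro-2H-chromen-3-yl]mercury (racemic, configuration not assigned) | CC(=O)O[Hg]C1C(O)c2c(OC)cc(OC)c(OC)c2OC1c1cc(OC)c(OC)c(OC)c1OC
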